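## Structural features

The target is a monocyclic elemane: one cyclohexane and no second ring, numbered here C5 (bearing the 3-hydroxyprop-1-en-2-yl group C4(=C3)C15), C6 (OH), C7 (bearing the 1-carboxyvinyl group C11(=C13)C12), C8 (acyloxy), C9 (CH2) and C10 (methyl C14, vinyl C1=C2). C10 is an all-carbon quaternary centre, C5, C6, C7 and C8 are four contiguous stereocentres beside it, and the (S)-3-hydroxy-2-methylpropanoyl ester carries a sixth, remote one. Read from the SMILES, the C10 methyl and the substituents on C5, C6, C7 and C8 all lie on one ring face (5R,6S,7S,8R,10S); in the chair that keeps the C5 and C7 groups equatorial, the methyl, O6 and O8 are syn-axial. Fragile elements are the γ-hydroxy acrylic acid (C6–OH cis to the C7 side chain, able to lactonise), the O8 ester syn to a free O6–H (acyl migration), the acrylate acceptor and the epimerisable α-centre of the ester. The real difficulty is crowding five groups onto one face around a quaternary carbon while keeping three primary oxygens (C12, C15, side chain) and two secondary ones (C6, C8) distinguishable. The key step exploits the fact that C6–OH, C5 and the C4=C3 methylene form a homoallylic alcohol with the carbinol and allylic substituents cis on the ring. That is the pattern left when the γ-carbon (C5) of a 2-(oxymethyl)allylboron unit adds to a C6 aldehyde, an addition that also closes the C5–C10 ring.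

## Logic of the disconnections

36 back to 31: no skeletal bond is cut. The three O–Si bonds are removed from the plan last, C12 is stepped back from acid (35) to aldehyde (34) to alcohol (33) to its PMB ether (32), and the C6 silyl ether is taken off to reach 31. The reason is that the hydroxy acid is the most fragile part and must appear only at the end. The gain is a fully masked intermediate. The demand is that O6 is silylated before C12 is oxidised (otherwise lactol and lactone form), and that the final fluoride step causes neither lactonisation nor acyl migration.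

31 to 30 + 23: the C8 O–acyl bond is cut. Keeping O8 unacylated through the ring closure lets it steer that closure and avoids a β-acyloxy aldehyde. The gain is a diol and a simple chiral acid. The demand is that the forward acylation chooses O8 over the more hindered O6.

30 to 28: the C5–C6 bond is cut, which opens the only ring (key disconnection). The gain is an open chain with three stereocentres (C7, C8, C10) and one alkene of defined geometry. The demands are a boronate with C10 cis to CH2B, a free O8–H, and release of the aldehyde under neutral conditions. That geometry is (E) by the sequence rules, because CH2OSi outranks CH2B; the label (Z) would be wrong for it.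

28 to 27 to 26: C6 is returned to the alcohol and the C3–C4 bond (CH2B to alkene carbon) is cut back to a vinyl iodide. Boron is introduced late so that it never meets an aldehyde it should not attack. The gain is an inert handle. The demands are iodine cis to C10 and an oxidation that touches only the primary alcohol.

26 to 25 to 14 + 20: the C7–C8 bond is cut, a second homoallylic-alcohol retron (C8–OH, C7, C11=C13). This sets C7 and C8 together and brings in C6 and C11–C13 at once. The gain is two fragments of similar size. The demands are the geometry of 20 (CH2O cis to CH2B) for the relative configuration and a chiral acid catalyst for the aldehyde face.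

14 to 13 to 12 to 11 to 9: protecting-group and oxidation-level changes, then the C4–I bond is removed to reveal an alkyne. The reason is that a trans-hydrometalation of a propargylic alcohol gives exactly the needed iodide geometry. The demand is tin at C4 and trans addition in the presence of the vinyl group.

9 to 8 to 5 + 6: the C10–C5 bond is cut. An SN2′ alkynylation creates the quaternary centre and the vinyl group in one step from achiral pieces. The demand is catalyst control of the C10 configuration and a geometrically pure allylic phosphate.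

5 to 4 to 2 to 1: the C10–C14 and C1–C2 bonds are cut (methyl-metalation of an alkyne, then hydroxymethylation). The gain is a four-carbon alkynol. The demand is clean syn addition so that 4 is the pure (E) isomer.

20 to 19 to 18 to 16 to 15: the C11–C13 bond (CH2B) and then the C–I bond are cut back to a symmetrical alkynediol. The demand is hydroxyl-directed trans-hydroalumination so that iodine, and later CH2B, ends up cis to C6.

23 to 22 to 21: only O–Si and ester hydrolysis. The stereocentre is bought, and the demand is that it is not epimerised.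

## Other disconnections considered

Alternative 1: the cut removes C10–C14 and C5–C14, treating the C10 methyl as a cyclopropane methylene. The forward step is Et2Zn/CH2I2 cyclopropanation of cyclohexenol A1 to bicycloheptanol A2, delivered by the zinc alkoxide to the hydroxyl face.
- In its favour: directed cyclopropanation is among the most dependable face-selective reactions; the ring exists from the start; and the SMILES of A2 has the cyclopropane methylene, the C6 hydroxyl and the C8 silyloxy group all cis, as the target needs.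
- Against it here: A2 holds none of the three alkenyl side chains. Unmasking the methyl requires oxidising C6 to the ketone and opening the ring reductively, which destroys the C6 centre that directed the step. C5 must then be alkenylated, C7 functionalised, C6 reduced again and the vinyl group built from the CH2O arm.
- Comparison: on mechanism the facial control of this step is better founded than that of the chosen ring closure, and that is a point on which alternative 1 is superior. On structure it sets one quaternary centre where the chosen step sets two centres and the complete ring substitution. On step economy its precursor is shorter but its end-game is much longer.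

Alternative 2: the cut removes C1–C10 and C4–C5 without opening the ring. The forward step is conjugate addition of vinylmagnesium bromide with CuBr·SMe2 to enone A3, transmetalation of the enolate with ZnCl2, and coupling with bromide A4 using Pd2(dba)3 (zerovalent palladium) and P(t-Bu)3 to give ketone A5.
- In its favour: two skeletal bonds form in one flask; the vinyl group should enter anti to the C8 silyloxy group, which is what the target needs; and no open-chain stereocontrol is required.
- Against it here: the coupling takes place at an enolate carbon next to the new quaternary centre; the alkenylpalladium species from A4 carries a β-oxygen and can fragment; C5 is fixed only by equilibration α to the ketone; and C7 must still be alkenylated and C6 reduced to the axial alcohol.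
- Comparison: alternative 2 is the better plan in bonds made per step and in the length of the route to a ring carrying C10, C8 and C5. It is the equal of the chosen plan in that both must later acylate or differentiate hindered oxygens. It is weaker in that C6 and C7 remain to be set on a crowded ring, whereas the chosen step delivers C5 and C6 together with every carbon in place.

Alternative 3: the cut removes C7–C8. The forward step converts the C8 aldehyde of A6 into an acyl anion equivalent with the thiazol-2-ylidene from 3-benzyl-5-(2-hydroxyethyl)-4-methylthiazolium chloride and triethylamine. This adds to C7 of the 2-(acetoxymethyl)enoate, closes the six-membered ketone 6-exo-trig and expels acetate to give acrylate A7.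
- In its favour: the ring and the C11=C13 methylene form together; C12 arrives already at the acid oxidation level as an allyl ester, which removes the three redox and protecting-group steps of the chosen end-game (a clear advantage); and no metal is needed.
- Against it here: A6 must already contain the C5/C6/C10 triad, including the quaternary centre, in open-chain form; its aldehyde is enolisable; the acceptor is β-substituted and flanked by a silyloxy group that can be lost by elimination; and the C8 ketone must afterwards be reduced to the axial alcohol and acylated on the ring, where O8 is syn-axial to the methyl group.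
- Comparison: on structure it closes the same ring but sets one centre (C7, epimerisable next to the new ketone) where the chosen step sets two. On mechanism neither plan has its face control assured. On step economy after the key step alternative 3 is better, but before the key step it is worse.

Key step: step 20

Remark on descriptors: the boronate geometry needed for a cis C5/C6 pair has C10 cis to CH2B. Because CH2OSi outranks CH2B this isomer is (E), and it is named so throughout.

Remark on design: the C8 hydroxyl is left free in the ring closure and acylated afterwards. With an acyloxy group on C8, the chair that leads to the target carries three syn-axial groups and opposes the C8–O and C6=O dipoles, so the wrong face would be expected to be preferred.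

Assumption: the enantiomer of each chiral catalyst (steps 4 and 16) is chosen by the accepted model and confirmed on the product.

Step 1
Reactants: 1 but-3-yn-1-ol
Product: 2 1-[(but-3-yn-1-yloxy)methyl]-4-methoxybenzene
Conditions: NaH, PMBCl, Bu4NI (cat.), THF, 0 °C → rt
Reagents that add atoms: 4-methoxybenzyl chloride, COc1ccc(CCl)cc1
Why: Williamson etherification of the primary alkoxide; the PMB ether is stable to the organoaluminium steps and is later removed without touching silyl ethers.

Step 2
Reactants: 2 1-[(but-3-yn-1-yloxy)methyl]-4-methoxybenzene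
Product: 4 (E)-5-[(4-methoxybenzyl)oxy]-3-methylpent-2-en-1-ol, via alkenyldimethylalane 3 (not isolated)
Conditions: Me3Al, Cp2ZrCl2 (20 mol %), CH2Cl2, 0 °C → rt; then n-BuLi, (CH2O)n, THF, −78 °C → rt
Reagents that add atoms: trimethylaluminium, C[Al](C)C; paraformaldehyde (as formaldehyde), C=O
Why: Zirconium-catalysed carboalumination adds methyl and aluminium syn across the terminal alkyne (methyl to the internal carbon). The derived aluminate is hydroxymethylated with retention, so only the (E)-alkene should form.

Step 3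
Reactants: 4 (E)-5-[(4-methoxybenzyl)oxy]-3-methylpent-2-en-1-ol
Product: 5 diethyl (E)-5-[(4-methoxybenzyl)oxy]-3-methylpent-2-en-1-yl phosphate
Conditions: ClP(O)(OEt)2, Et3N, DMAP (cat.), CH2Cl2, 0 °C
Reagents that add atoms: diethyl chlorophosphate, CCOP(=O)(Cl)OCC
Why: Phosphorylation of the primary allylic alcohol gives the leaving group used in copper-catalysed allylic substitution.

Step 4
Reactants: 5 diethyl (E)-5-[(4-methoxybenzyl)oxy]-3-methylpent-2-en-1-yl phosphate; 6 tert-butyldimethyl(prop-2-yn-1-yloxy)silane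
Product: 8 tert-butyl{[(4S)-4-{2-[(4-methoxybenzyl)oxy]ethyl}-4-methylhex-5-en-2-yn-1-yl]oxy}dimethylsilane, via alkynyldiisobutylalane 7 (not isolated)
Conditions: 6, i-Bu2AlH, Et3N (5 mol %), toluene, rt → 50 °C; then CuCl2·2H2O (5 mol %), chiral sulfonate-bearing imidazolinium salt (N-heterocyclic carbene precursor, 5.5 mol %), 5, THF, −30 °C → rt
Reagents that add atoms: none
Why: Copper-catalysed enantioselective SN2′ allylic substitution with a dialkyl(alkynyl)alane: the alkynyl group adds to the methyl-bearing alkene carbon and the phosphate leaves, creating the C10 quaternary centre and the vinyl group together. The chiral carbene–copper complex selects the alkene face, and the ligand enantiomer is chosen to give (S).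

Step 5
Reactants: 8 tert-butyl{[(4S)-4-{2-[(4-methoxybenzyl)oxy]ethyl}-4-methylhex-5-en-2-yn-1-yl]oxy}dimethylsilane
Product: 9 (4S)-4-{2-[(4-methoxybenzyl)oxy]ethyl}-4-methylhex-5-en-2-yn-1-ol
Conditions: TBAF, THF, 0 °C
Reagents that add atoms: none
Why: Fluoride cleaves the only silyl ether and frees the propargylic hydroxyl that directs the next step.

Step 6
Reactants: 9 (4S)-4-{2-[(4-methoxybenzyl)oxy]ethyl}-4-methylhex-5-en-2-yn-1-ol
Product: 11 (2Z,4S)-2-iodo-4-{2-[(4-methoxybenzyl)oxy]ethyl}-4-methylhexa-2,5-dien-1-ol, via vinylstannane 10 (not isolated)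
Conditions: [Cp*RuCl]4 (2.5 mol %), Bu3SnH, CH2Cl2, rt; then I2, CH2Cl2, 0 °C
Reagents that add atoms: iodine, II
Why: Ruthenium-catalysed trans-hydrostannation of a propargylic alcohol: the hydroxyl hydrogen-bonds to the chloride on ruthenium and places tin on the carbinol-side carbon (C4), with hydrogen added trans at C5, so tin lies cis to C10. Iododestannylation retains this geometry, and the terminal vinyl group is not a substrate for this catalyst.

Step 7
Reactants: 11 (2Z,4S)-2-iodo-4-{2-[(4-methoxybenzyl)oxy]ethyl}-4-methylhexa-2,5-dien-1-ol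
Product: 12 tert-butyl{[(2Z,4S)-2-iodo-4-{2-[(4-methoxybenzyl)oxy]ethyl}-4-methylhexa-2,5-dien-1-yl]oxy}dimethylsilane
Conditions: TBSCl, imidazole, CH2Cl2, rt
Reagents that add atoms: tert-butyldimethylsilyl chloride, CC(C)(C)[Si](C)(C)Cl
Why: Silylation of the primary allylic alcohol; this C15 silyl ether stays in place until the last step.

Step 8
Reactants: 12 tert-butyl{[(2Z,4S)-2-iodo-4-{2-[(4-methoxybenzyl)oxy]ethyl}-4-methylhexa-2,5-dien-1-yl]oxy}dimethylsilane
Product: 13 (3S,4Z)-6-[(tert-butyldimethylsilyl)oxy]-3-ethenyl-5-iodo-3-methylhex-4-en-1-ol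
Conditions: DDQ, CH2Cl2/pH 7 buffer, 0 °C
Reagents that add atoms: none
Why: Oxidative cleavage of the PMB ether by hydride abstraction and hydrolysis; the silyl ether, vinyl iodide and alkenes are inert to DDQ.

Step 9
Reactants: 13 (3S,4Z)-6-[(tert-butyldimethylsilyl)oxy]-3-ethenyl-5-iodo-3-methylhex-4-en-1-ol
Product: 14 (3S,4Z)-6-[(tert-butyldimethylsilyl)oxy]-3-ethenyl-5-iodo-3-methylhex-4-enal
Conditions: DMP (1,1,1-triacetoxy-1,1-dihydro-1,2-benziodoxol-3(1H)-one), NaHCO3, CH2Cl2, 0 °C → rt
Reagents that add atoms: none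
Why: Periodinane oxidation of a primary alcohol under buffered conditions; the aldehyde has no α-stereocentre to lose.

Step 10
Reactants: 15 but-2-yne-1,4-diol
Product: 16 4-[(4-methoxybenzyl)oxy]but-2-yn-1-ol
Conditions: NaH (1 equiv), PMBCl, Bu4NI (cat.), THF/DMF, 0 °C → rt (15 in threefold excess)
Reagents that add atoms: 4-methoxybenzyl chloride, COc1ccc(CCl)cc1
Why: Statistical mono-etherification of a symmetrical diol; the excess diol suppresses the bis-ether and is removed by aqueous extraction.

Step 11
Reactants: 16 4-[(4-methoxybenzyl)oxy]but-2-yn-1-ol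
Product: 18 (2Z)-3-iodo-4-[(4-methoxybenzyl)oxy]but-2-en-1-ol, via cyclic alkenylaluminate 17 (not isolated)
Conditions: NaAlH2(OCH2CH2OMe)2, THF, 0 °C; then I2, THF, −78 °C
Reagents that add atoms: iodine, II
Why: Hydroxyl-directed trans-hydroalumination: the aluminium alkoxide delivers hydride to the near alkyne carbon and aluminium ends on the far one inside a five-membered ring. Iodinolysis with retention puts iodine cis to CH2OH; low temperature prevents loss of the β-alkoxy group.

Step 12
Reactants: 18 (2Z)-3-iodo-4-[(4-methoxybenzyl)oxy]but-2-en-1-ol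
Product: 19 triethyl{[(2Z)-3-iodo-4-[(4-methoxybenzyl)oxy]but-2-en-1-yl]oxy}silane
Conditions: TESCl, imidazole, CH2Cl2, 0 °C
Reagents that add atoms: chlorotriethylsilane, CC[Si](Cl)(CC)CC
Why: Silylation; the triethylsilyl ether is chosen because it can be removed later beside tert-butyldimethylsilyl ethers.

Step 13
Reactants: 19 triethyl{[(2Z)-3-iodo-4-[(4-methoxybenzyl)oxy]but-2-en-1-yl]oxy}silane
Product: 20 triethyl{[(2E)-4-[(4-methoxybenzyl)oxy]-3-[(4,4,5,5-tetramethyl-1,3,2-dioxaborolan-2-yl)methyl]but-2-en-1-yl]oxy}silane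
Conditions: IZnCH2B(pin) (from ICH2B(pin), Zn dust, THF), Pd(PPh3)4 (5 mol %), THF, rt → 40 °C
Reagents that add atoms: (pinacolatoboryl)methylzinc iodide, CC1(C)OB(C[Zn]I)OC1(C)C, made in the flask from 2-(iodomethyl)-4,4,5,5-tetramethyl-1,3,2-dioxaborolane, CC1(C)OB(CI)OC1(C)C
Why: Negishi coupling of an alkenyl iodide with a borylmethylzinc reagent gives the allylboronate with retention of alkene geometry, so CH2B is cis to the CH2OSi carbon. No π-allyl intermediate is involved that could scramble the geometry.

Step 14
Reactants: 21 methyl (S)-3-hydroxy-2-methylpropanoate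
Product: 22 methyl (S)-3-[(tert-butyldimethylsilyl)oxy]-2-methylpropanoate
Conditions: TBSCl, imidazole, DMF, rt
Reagents that add atoms: tert-butyldimethylsilyl chloride, CC(C)(C)[Si](C)(C)Cl
Why: Silylation of the primary alcohol prevents self-acylation in step 21.

Step 15
Reactants: 22 methyl (S)-3-[(tert-butyldimethylsilyl)oxy]-2-methylpropanoate
Product: 23 (S)-3-[(tert-butyldimethylsilyl)oxy]-2-methylpropanoic acid
Conditions: LiOH, THF/H2O, 0 °C → rt; then 0.5 M HCl to pH 4, 0 °C
Reagents that add atoms: lithium hydroxide, [Li+].[OH-]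
Why: Saponification at low temperature; once the carboxylate has formed the α-centre is not enolised under these conditions.

Step 16
Reactants: 14 (3S,4Z)-6-[(tert-butyldimethylsilyl)oxy]-3-ethenyl-5-iodo-3-methylhex-4-enal; 20 triethyl{[(2E)-4-[(4-methoxybenzyl)oxy]-3-[(4,4,5,5-tetramethyl-1,3,2-dioxaborolan-2-yl)methyl]but-2-en-1-yl]oxy}silane
Product: 25 (2S,3R,5S,6Z)-8-[(tert-butyldimethylsilyl)oxy]-5-ethenyl-7-iodo-2-{3-[(4-methoxybenzyl)oxy]prop-1-en-2-yl}-5-methyl-1-[(triethylsilyl)oxy]oct-6-en-3-ol, via O-boryl adduct 24 (not isolated)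
Conditions: (S)-3,3′-bis(2,4,6-triisopropylphenyl)-1,1′-binaphthyl-2,2′-diyl hydrogen phosphate [(S)-TRIP] (10 mol %), 4 Å MS, toluene, −30 → 0 °C; aqueous NaHCO3
Reagents that add atoms: none
Why: Chiral phosphoric acid-catalysed allylboration through a closed chair. The CH2OSi group cis to CH2B sits axial, which gives the syn-crotylation-type relationship of C7 and C8 (the target's C7/C8 pattern). The acid, bound to the boronate oxygen and the formyl hydrogen, directs attack to the si face of the aldehyde and so sets C8 as (R); the remote C10 centre should exert little influence.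

Step 17
Reactants: 25 (2S,3R,5S,6Z)-8-[(tert-butyldimethylsilyl)oxy]-5-ethenyl-7-iodo-2-{3-[(4-methoxybenzyl)oxy]prop-1-en-2-yl}-5-methyl-1-[(triethylsilyl)oxy]oct-6-en-3-ol
Product: 26 (2S,3R,5S,6Z)-8-[(tert-butyldimethylsilyl)oxy]-5-ethenyl-7-iodo-2-{3-[(4-methoxybenzyl)oxy]prop-1-en-2-yl}-5-methyloct-6-ene-1,3-diol
Conditions: PPTS (cat.), MeOH/CH2Cl2, 0 °C
Reagents that add atoms: none
Why: Mild acid methanolysis removes the primary triethylsilyl ether much faster than the tert-butyldimethylsilyl ether; doing this before boron is introduced keeps the allylboronate away from protic acid.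

Step 18
Reactants: 26 (2S,3R,5S,6Z)-8-[(tert-butyldimethylsilyl)oxy]-5-ethenyl-7-iodo-2-{3-[(4-methoxybenzyl)oxy]prop-1-en-2-yl}-5-methyloct-6-ene-1,3-diol
Product: 27 (2S,3R,5S,6E)-7-{[(tert-butyldimethylsilyl)oxy]methyl}-5-ethenyl-2-{3-[(4-methoxybenzyl)oxy]prop-1-en-2-yl}-5-methyl-8-(4,4,5,5-tetramethyl-1,3,2-dioxaborolan-2-yl)oct-6-ene-1,3-diol
Conditions: IZnCH2B(pin) (4 equiv, from ICH2B(pin), Zn dust, THF), Pd(PPh3)4 (10 mol %), THF, 40 °C
Reagents that add atoms: (pinacolatoboryl)methylzinc iodide, CC1(C)OB(C[Zn]I)OC1(C)C, made in the flask from 2-(iodomethyl)-4,4,5,5-tetramethyl-1,3,2-dioxaborolane, CC1(C)OB(CI)OC1(C)C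
Why: The same Negishi coupling as in step 13, now on the hindered C4 iodide: retention places CH2B cis to C10, the geometry the ring closure needs. Excess reagent covers the two hydroxyl protons, and the pinacol ester does not exchange with the diol.

Step 19
Reactants: 27 (2S,3R,5S,6E)-7-{[(tert-butyldimethylsilyl)oxy]methyl}-5-ethenyl-2-{3-[(4-methoxybenzyl)oxy]prop-1-en-2-yl}-5-methyl-8-(4,4,5,5-tetramethyl-1,3,2-dioxaborolan-2-yl)oct-6-ene-1,3-diol
Product: 28 (2R,3R,5S,6E)-7-{[(tert-butyldimethylsilyl)oxy]methyl}-5-ethenyl-3-hydroxy-2-{3-[(4-methoxybenzyl)oxy]prop-1-en-2-yl}-5-methyl-8-(4,4,5,5-tetramethyl-1,3,2-dioxaborolan-2-yl)oct-6-enal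
Conditions: TEMPO (10 mol %), PhI(OAc)2, NaHCO3, CH2Cl2, 0 °C; cold neutral work-up, no chromatography
Reagents that add atoms: none
Why: Oxoammonium oxidation is much faster for the primary than for the secondary alcohol of a 1,3-diol, and the pinacol boronate, a weak nucleophile, should be left alone. The β-hydroxy aldehyde is carried on at once, and any ring closure that has already begun leads to the same product as step 20.

Step 20
Reactants: 28 (2R,3R,5S,6E)-7-{[(tert-butyldimethylsilyl)oxy]methyl}-5-ethenyl-3-hydroxy-2-{3-[(4-methoxybenzyl)oxy]prop-1-en-2-yl}-5-methyl-8-(4,4,5,5-tetramethyl-1,3,2-dioxaborolan-2-yl)oct-6-enal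
Product: 30 (1R,2R,3S,4R,5S)-4-{3-[(tert-butyldimethylsilyl)oxy]prop-1-en-2-yl}-5-ethenyl-2-{3-[(4-methoxybenzyl)oxy]prop-1-en-2-yl}-5-methylcyclohexane-1,3-diol, via O-boryl cyclohexane 29 (not isolated)
Conditions: toluene (0.02 M), 4 Å MS, 0 °C → rt; then pH 7 buffer
Reagents that add atoms: none
Why: Thermal intramolecular allylboration: boron binds the C6 carbonyl oxygen and the γ-carbon C5 adds to C6 through a closed six-membered chair while the double bond moves to C4=C3; the closest known reaction type is the cyclisation of ω-formyl allylboronic esters to 2-alkenylcycloalkanols. The cyclohexane closes 6-exo-trig at the aldehyde as a second chair fused to the transition-state ring. Because C10 is cis to CH2B on the C5=C4 bond it must sit axial in the transition-state ring while C7 sits equatorial, so the fusion is cis and the C6 oxygen (axial) and C4 (equatorial) end up cis; this relation of C5 to C6 is secured by the alkene geometry built in steps 6 and 18. The ring face is decided between two cis-fused chairs: the wanted one keeps the C7 alkenyl group equatorial and has O8, O6 and the C10 methyl syn-axial, the other puts the C7 group axial with the new C–O bond anti to C8–O. With an acyloxy group on C8 the second would be expected to win, which is why O8 is left as a free hydroxyl. In toluene it remains hydrogen-bonded to the aldehyde oxygen (or exchanges onto boron), which is possible only when O8 and O6 are syn, so the 1,3-diaxial contact becomes an attraction and the bound carbonyl is activated. C5 then attacks anti to the C7 alkenyl group within this hydrogen-bonded array and gives the all-cis diol, fixing C6 as (S) and C5 as (R). No external reagent is needed, so the PMB ether, the silyl ether and the β-hydroxy aldehyde (less prone to elimination than a β-acyloxy aldehyde) survive, and boron leaves as the pinacol borate on work-up.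

Step 21
Reactants: 30 (1R,2R,3S,4R,5S)-4-{3-[(tert-butyldimethylsilyl)oxy]prop-1-en-2-yl}-5-ethenyl-2-{3-[(4-methoxybenzyl)oxy]prop-1-en-2-yl}-5-methylcyclohexane-1,3-diol; 23 (S)-3-[(tert-butyldimethylsilyl)oxy]-2-methylpropanoic acid
Product: 31 (1R,2S,3S,4R,5S)-4-{3-[(tert-butyldimethylsilyl)oxy]prop-1-en-2-yl}-5-ethenyl-3-hydroxy-2-{3-[(4-methoxybenzyl)oxy]prop-1-en-2-yl}-5-methylcyclohexyl (2S)-3-[(tert-butyldimethylsilyl)oxy]-2-methylpropanoate
Conditions: 23, 2,4,6-Cl3C6H2COCl, Et3N, toluene, rt; then 30, DMAP, toluene, rt → 40 °C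
Reagents that add atoms: none
Why: Yamaguchi esterification. O8 has a methylene (C9) on one side, whereas O6 is flanked by two alkenyl-bearing carbons, so the mixed anhydride should acylate O8. Any O6 ester can migrate across the syn-1,3 diol to the less crowded O8 position, which should be the more stable isomer.

Step 22
Reactants: 31 (1R,2S,3S,4R,5S)-4-{3-[(tert-butyldimethylsilyl)oxy]prop-1-en-2-yl}-5-ethenyl-3-hydroxy-2-{3-[(4-methoxybenzyl)oxy]prop-1-en-2-yl}-5-methylcyclohexyl (2S)-3-[(tert-butyldimethylsilyl)oxy]-2-methylpropanoate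
Product: 32 C6 triethylsilyl ether of 31 (ring configuration unchanged)
Conditions: TESOTf, 2,6-lutidine, CH2Cl2, −78 → 0 °C
Reagents that add atoms: triethylsilyl trifluoromethanesulfonate, CC[Si](CC)(CC)OS(=O)(=O)C(F)(F)F
Why: The silyl triflate is reactive enough for the hindered axial hydroxyl; masking O6 prevents lactol and lactone formation when C12 is oxidised.

Step 23
Reactants: 32 C6 triethylsilyl ether of 31
Product: 33 C12 primary allylic alcohol (32 without the 4-methoxybenzyl group)
Conditions: DDQ, CH2Cl2/pH 7 buffer, 0 °C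
Reagents that add atoms: none
Why: Oxidative PMB cleavage frees only the C12 hydroxyl; silyl ethers, the ester and the alkenes are inert.

Step 24
Reactants: 33 C12 primary allylic alcohol
Product: 34 C12 aldehyde (2-substituted propenal on C7; other groups as in 33)
Conditions: MnO2, CH2Cl2, rt
Reagents that add atoms: none
Why: MnO2 oxidises the only free allylic alcohol; the other allylic oxygen (C15) is silylated.

Step 25
Reactants: 34 C12 aldehyde
Product: 35 C12 carboxylic acid (2-substituted propenoic acid on C7; O6 triethylsilyl and both tert-butyldimethylsilyl ethers intact)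
Conditions: NaClO2, NaH2PO4, 2-methylbut-2-ene, t-BuOH/H2O, 0 °C → rt
Reagents that add atoms: sodium chlorite, [Na+].[O-]Cl=O
Why: Pinnick oxidation converts the enal into the acrylic acid without touching the alkenes; the scavenger removes hypochlorous acid.

Step 26
Reactants: 35 C12 carboxylic acid
Product: 36 2-[(1S,2S,3R,4S,6R)-4-ethenyl-2-hydroxy-6-{[(2S)-3-hydroxy-2-methylpropanoyl]oxy}-3-(3-hydroxyprop-1-en-2-yl)-4-methylcyclohexyl]prop-2-enoic acid
Conditions: HF·pyridine, pyridine, THF, 0 °C → rt
Reagents that add atoms: none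
Why: Buffered fluoride desilylation removes the triethylsilyl ether and both primary tert-butyldimethylsilyl ethers; the excess pyridine keeps the medium too weakly acidic for lactonisation, and the absence of strong base avoids acyl migration.

Compound list

1 | but-3-yn-1-ol | C#CCCO | starting material
2 | 1-[(but-3-yn-1-yloxy)methyl]-4-methoxybenzene | C#CCCOCc1ccc(OC)cc1 | intermediate
3 | dimethyl[(E)-4-[(4-methoxybenzyl)oxy]-2-methylbut-1-en-1-yl]alane | C[Al](C)/C=C(\C)CCOCc1ccc(OC)cc1 | intermediate
4 | (E)-5-[(4-methoxybenzyl)oxy]-3-methylpent-2-en-1-ol | OC/C=C(\C)CCOCc1ccc(OC)cc1 | intermediate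
5 | diethyl (E)-5-[(4-methoxybenzyl)oxy]-3-methylpent-2-en-1-yl phosphate | CCOP(=O)(OCC)OC/C=C(\C)CCOCc1ccc(OC)cc1 | intermediate
6 | tert-butyldimethyl(prop-2-yn-1-yloxy)silane | C#CCO[Si](C)(C)C(C)(C)C | starting material
7 | {3-[(tert-butyldimethylsilyl)oxy]prop-1-yn-1-yl}diisobutylalane | CC(C)C[Al](CC(C)C)C#CCO[Si](C)(C)C(C)(C)C | intermediate
8 | tert-butyl{[(4S)-4-{2-[(4-methoxybenzyl)oxy]ethyl}-4-methylhex-5-en-2-yn-1-yl]oxy}dimethylsilane | COc1ccc(COCC[C@@](C)(C=C)C#CCO[Si](C)(C)C(C)(C)C)cc1 | intermediate
9 | (4S)-4-{2-[(4-methoxybenzyl)oxy]ethyl}-4-methylhex-5-en-2-yn-1-ol | COc1ccc(COCC[C@@](C)(C=C)C#CCO)cc1 | intermediate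
10 | (2Z,4S)-4-{2-[(4-methoxybenzyl)oxy]ethyl}-4-methyl-2-(tributylstannyl)hexa-2,5-dien-1-ol | COc1ccc(COCC[C@@](C)(C=C)/C=C(/CO)[Sn](CCCC)(CCCC)CCCC)cc1 | intermediate
11 | (2Z,4S)-2-iodo-4-{2-[(4-methoxybenzyl)oxy]ethyl}-4-methylhexa-2,5-dien-1-ol | COc1ccc(COCC[C@@](C)(C=C)/C=C(\I)CO)cc1 | intermediate
12 | tert-butyl{[(2Z,4S)-2-iodo-4-{2-[(4-methoxybenzyl)oxy]ethyl}-4-methylhexa-2,5-dien-1-yl]oxy}dimethylsilane | COc1ccc(COCC[C@@](C)(C=C)/C=C(\I)CO[Si](C)(C)C(C)(C)C)cc1 | intermediate
13 | (3S,4Z)-6-[(tert-butyldimethylsilyl)oxy]-3-ethenyl-5-iodo-3-methylhex-4-en-1-ol | OCC[C@@](C)(C=C)/C=C(\I)CO[Si](C)(C)C(C)(C)C | intermediate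
14 | (3S,4Z)-6-[(tert-butyldimethylsilyl)oxy]-3-ethenyl-5-iodo-3-methylhex-4-enal | O=CC[C@@](C)(C=C)/C=C(\I)CO[Si](C)(C)C(C)(C)C | intermediate
15 | but-2-yne-1,4-diol | OCC#CCO | starting material
16 | 4-[(4-methoxybenzyl)oxy]but-2-yn-1-ol | OCC#CCOCc1ccc(OC)cc1 | intermediate
17 | sodium 2,2-bis(2-methoxyethoxy)-3-{[(4-methoxybenzyl)oxy]methyl}-2,5-dihydro-1,2-oxaluminol-2-uide (five-membered O–Al–C=C–C alkenylaluminate) | COCCO[Al-]1(OCCOC)OCC=C1COCc1ccc(OC)cc1.[Na+] | intermediate
18 | (2Z)-3-iodo-4-[(4-methoxybenzyl)oxy]but-2-en-1-ol | OC/C=C(\I)COCc1ccc(OC)cc1 | intermediate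
19 | triethyl{[(2Z)-3-iodo-4-[(4-methoxybenzyl)oxy]but-2-en-1-yl]oxy}silane | CC[Si](CC)(CC)OC/C=C(\I)COCc1ccc(OC)cc1 | intermediate
20 | triethyl{[(2E)-4-[(4-methoxybenzyl)oxy]-3-[(4,4,5,5-tetramethyl-1,3,2-dioxaborolan-2-yl)methyl]but-2-en-1-yl]oxy}silane (CH2OSi cis to CH2B) | CC[Si](CC)(CC)OC/C=C(/COCc1ccc(OC)cc1)CB1OC(C)(C)C(C)(C)O1 | intermediate
21 | methyl (S)-3-hydroxy-2-methylpropanoate | COC(=O)[C@@H](C)CO | starting material
22 | methyl (S)-3-[(tert-butyldimethylsilyl)oxy]-2-methylpropanoate | COC(=O)[C@@H](C)CO[Si](C)(C)C(C)(C)C | intermediate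
23 | (S)-3-[(tert-butyldimethylsilyl)oxy]-2-methylpropanoic acid | OC(=O)[C@@H](C)CO[Si](C)(C)C(C)(C)C | intermediate
24 | C8 O-(pinacolatoboryl) ester of 25 | CC[Si](CC)(CC)OC[C@H](C(=C)COCc1ccc(OC)cc1)[C@H](OB1OC(C)(C)C(C)(C)O1)C[C@@](C)(C=C)/C=C(\I)CO[Si](C)(C)C(C)(C)C | intermediate
25 | (2S,3R,5S,6Z)-8-[(tert-butyldimethylsilyl)oxy]-5-ethenyl-7-iodo-2-{3-[(4-methoxybenzyl)oxy]prop-1-en-2-yl}-5-methyl-1-[(triethylsilyl)oxy]oct-6-en-3-ol | CC[Si](CC)(CC)OC[C@H](C(=C)COCc1ccc(OC)cc1)[C@H](O)C[C@@](C)(C=C)/C=C(\I)CO[Si](C)(C)C(C)(C)C | intermediate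
26 | (2S,3R,5S,6Z)-8-[(tert-butyldimethylsilyl)oxy]-5-ethenyl-7-iodo-2-{3-[(4-methoxybenzyl)oxy]prop-1-en-2-yl}-5-methyloct-6-ene-1,3-diol | OC[C@H](C(=C)COCc1ccc(OC)cc1)[C@H](O)C[C@@](C)(C=C)/C=C(\I)CO[Si](C)(C)C(C)(C)C | intermediate
27 | (2S,3R,5S,6E)-7-{[(tert-butyldimethylsilyl)oxy]methyl}-5-ethenyl-2-{3-[(4-methoxybenzyl)oxy]prop-1-en-2-yl}-5-methyl-8-(4,4,5,5-tetramethyl-1,3,2-dioxaborolan-2-yl)oct-6-ene-1,3-diol | OC[C@H](C(=C)COCc1ccc(OC)cc1)[C@H](O)C[C@@](C)(C=C)/C=C(/CO[Si](C)(C)C(C)(C)C)CB1OC(C)(C)C(C)(C)O1 | intermediate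
28 | (2R,3R,5S,6E)-7-{[(tert-butyldimethylsilyl)oxy]methyl}-5-ethenyl-3-hydroxy-2-{3-[(4-methoxybenzyl)oxy]prop-1-en-2-yl}-5-methyl-8-(4,4,5,5-tetramethyl-1,3,2-dioxaborolan-2-yl)oct-6-enal (precursor of the key step) | O=C[C@H](C(=C)COCc1ccc(OC)cc1)[C@H](O)C[C@@](C)(C=C)/C=C(/CO[Si](C)(C)C(C)(C)C)CB1OC(C)(C)C(C)(C)O1 | intermediate
29 | C6 O-(pinacolatoboryl) ester of 30 | C=C[C@]1(C)C[C@@H](O)[C@@H](C(=C)COCc2ccc(OC)cc2)[C@@H](OB2OC(C)(C)C(C)(C)O2)[C@H]1C(=C)CO[Si](C)(C)C(C)(C)C | intermediate
30 | (1R,2R,3S,4R,5S)-4-{3-[(tert-butyldimethylsilyl)oxy]prop-1-en-2-yl}-5-ethenyl-2-{3-[(4-methoxybenzyl)oxy]prop-1-en-2-yl}-5-methylcyclohexane-1,3-diol (methyl and the four ring substituents all cis) | C=C[C@]1(C)C[C@@H](O)[C@@H](C(=C)COCc2ccc(OC)cc2)[C@@H](O)[C@H]1C(=C)CO[Si](C)(C)C(C)(C)C | intermediate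
31 | (1R,2S,3S,4R,5S)-4-{3-[(tert-butyldimethylsilyl)oxy]prop-1-en-2-yl}-5-ethenyl-3-hydroxy-2-{3-[(4-methoxybenzyl)oxy]prop-1-en-2-yl}-5-methylcyclohexyl (2S)-3-[(tert-butyldimethylsilyl)oxy]-2-methylpropanoate | C=C[C@]1(C)C[C@@H](OC(=O)[C@@H](C)CO[Si](C)(C)C(C)(C)C)[C@@H](C(=C)COCc2ccc(OC)cc2)[C@@H](O)[C@H]1C(=C)CO[Si](C)(C)C(C)(C)C | intermediate
32 | C6 triethylsilyl ether of 31 (all-cis ring as in 31) | C=C[C@]1(C)C[C@@H](OC(=O)[C@@H](C)CO[Si](C)(C)C(C)(C)C)[C@@H](C(=C)COCc2ccc(OC)cc2)[C@@H](O[Si](CC)(CC)CC)[C@H]1C(=C)CO[Si](C)(C)C(C)(C)C | intermediate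
33 | C12 allylic alcohol: 32 with 3-hydroxyprop-1-en-2-yl on C7 | C=C[C@]1(C)C[C@@H](OC(=O)[C@@H](C)CO[Si](C)(C)C(C)(C)C)[C@@H](C(=C)CO)[C@@H](O[Si](CC)(CC)CC)[C@H]1C(=C)CO[Si](C)(C)C(C)(C)C | intermediate
34 | C12 aldehyde: 33 with 3-oxoprop-1-en-2-yl on C7 | C=C[C@]1(C)C[C@@H](OC(=O)[C@@H](C)CO[Si](C)(C)C(C)(C)C)[C@@H](C(=C)C=O)[C@@H](O[Si](CC)(CC)CC)[C@H]1C(=C)CO[Si](C)(C)C(C)(C)C | intermediate
35 | C12 acid: 2-substituted prop-2-enoic acid with O6 triethylsilyl and two tert-butyldimethylsilyl ethers | C=C[C@]1(C)C[C@@H](OC(=O)[C@@H](C)CO[Si](C)(C)C(C)(C)C)[C@@H](C(=C)C(=O)O)[C@@H](O[Si](CC)(CC)CC)[C@H]1C(=C)CO[Si](C)(C)C(C)(C)C | intermediate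
36 | 2-[(1S,2S,3R,4S,6R)-4-ethenyl-2-hydroxy-6-{[(2S)-3-hydroxy-2-methylpropanoyl]oxy}-3-(3-hydroxyprop-1-en-2-yl)-4-methylcyclohexyl]prop-2-enoic acid | C=C[C@]1(C)C[C@@H](OC(=O)[C@@H](C)CO)[C@@H](C(=C)C(=O)O)[C@@H](O)[C@H]1C(=C)CO | target

Total step count: 26. Longest linear sequence: 20 steps (steps 1–9, then 16–26). Side branches: steps 10–13 (boronate 20) and steps 14–15 (acid 23).

Steps least certain to work

Step 20 (key step). The most likely failure is poor facial discrimination between the two cis-fused chairs, which would give the ring with C5 and C6 both inverted. The hydrogen bond from O8–H may not outweigh the three syn-axial groups of the wanted chair; a second possibility is enolisation of the β,γ-unsaturated aldehyde before closure, eroding C7. Fallback: replace substrate control by catalyst control in the ester-bearing series. Starting from 25, acylation with 23 under the conditions of step 21 gives the ester iodide F1; PPTS in methanol gives the alcohol F2; Negishi coupling as in step 18 gives the allylboronate F3; buffered DMP oxidation gives the β-acyloxy aldehyde F4. F4 is closed at −30 °C with (S)-TRIP (10–20 mol %), which binds the pinacolate oxygen and the formyl hydrogen and selects the aldehyde face from outside the substrate. The O-boryl product F5 is hydrolysed on work-up to 31, where the route is rejoined after step 21.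

Step 6. Tin must end up cis to the quaternary C10, so the hydrostannation may be slow or lose regiocontrol. Fallback: a radical-chain, oxygen-directed hydrostannation. 9 with Ph3SnH and Et3B/air in toluene should place tin on C4 by anti addition to give the triphenylstannane F6, and iodine then converts F6 into 11.

Step 19. The oxidant may attack the allylboronate or over-oxidise the secondary alcohol, and the aldehyde may degrade during work-up. Fallback: oxidise before boron is present. 26 with TEMPO/PhI(OAc)2 gives the iodo β-hydroxy aldehyde F7; Negishi coupling of F7 with IZnCH2B(pin) then forms 28 in the flask, which closes through 29 to 30 without isolation.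

Step 21. Acylation of two hindered axial hydroxyls may be sluggish and poorly regioselective, with acyl migration to O6 or epimerisation of the acid's α-centre on forcing. Fallback: diol activation instead of acyl-transfer catalysis. 23 is converted with 1-chloro-N,N,2-trimethylprop-1-en-1-amine into the acid chloride F8. 30 and F8 are combined with 2-aminoethyl diphenylborinate (10 mol %) and i-Pr2NEt in MeCN; the borinate complex of the syn-1,3-diol should react at the less hindered O8 and give 31.

Step 26. Acid-promoted lactonisation between O6–H and the C12 acid, or migration of the ester from O8 to O6, may occur during desilylation. Fallback: keep the acid masked while the silyl groups are removed. 35 with allyl bromide and KHCO3 in DMF gives the allyl ester F9; HF·pyridine gives the triol allyl ester F10; Pd(PPh3)4 (zerovalent palladium) with morpholine in THF removes the allyl group under neutral conditions and gives 36.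

Further compounds

F1 | step 20 | C8 (2S)-3-[(tert-butyldimethylsilyl)oxy]-2-methylpropanoate of 25 | CC[Si](CC)(CC)OC[C@H](C(=C)COCc1ccc(OC)cc1)[C@H](OC(=O)[C@@H](C)CO[Si](C)(C)C(C)(C)C)C[C@@](C)(C=C)/C=C(\I)CO[Si](C)(C)C(C)(C)C
F2 | step 20 | F1 without the triethylsilyl group (C6 primary alcohol) | OC[C@H](C(=C)COCc1ccc(OC)cc1)[C@H](OC(=O)[C@@H](C)CO[Si](C)(C)C(C)(C)C)C[C@@](C)(C=C)/C=C(\I)CO[Si](C)(C)C(C)(C)C
F3 | step 20 | (E)-allylboronic pinacol ester from F2 (CH2B cis to C10) | OC[C@H](C(=C)COCc1ccc(OC)cc1)[C@H](OC(=O)[C@@H](C)CO[Si](C)(C)C(C)(C)C)C[C@@](C)(C=C)/C=C(/CO[Si](C)(C)C(C)(C)C)CB1OC(C)(C)C(C)(C)O1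
F4 | step 20 | C6 aldehyde of F3 (β-acyloxy aldehyde) | O=C[C@H](C(=C)COCc1ccc(OC)cc1)[C@H](OC(=O)[C@@H](C)CO[Si](C)(C)C(C)(C)C)C[C@@](C)(C=C)/C=C(/CO[Si](C)(C)C(C)(C)C)CB1OC(C)(C)C(C)(C)O1
F5 | step 20 | C6 O-(pinacolatoboryl) ester of 31 | C=C[C@]1(C)C[C@@H](OC(=O)[C@@H](C)CO[Si](C)(C)C(C)(C)C)[C@@H](C(=C)COCc2ccc(OC)cc2)[C@@H](OB2OC(C)(C)C(C)(C)O2)[C@H]1C(=C)CO[Si](C)(C)C(C)(C)C
F6 | step 6 | (2Z,4S)-4-{2-[(4-methoxybenzyl)oxy]ethyl}-4-methyl-2-(triphenylstannyl)hexa-2,5-dien-1-ol | COc1ccc(COCC[C@@](C)(C=C)/C=C(/CO)[Sn](c2ccccc2)(c2ccccc2)c2ccccc2)cc1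
F7 | step 19 | (2R,3R,5S,6Z)-8-[(tert-butyldimethylsilyl)oxy]-5-ethenyl-3-hydroxy-7-iodo-2-{3-[(4-methoxybenzyl)oxy]prop-1-en-2-yl}-5-methyloct-6-enal | O=C[C@H](C(=C)COCc1ccc(OC)cc1)[C@H](O)C[C@@](C)(C=C)/C=C(\I)CO[Si](C)(C)C(C)(C)C
F8 | step 21 | (S)-3-[(tert-butyldimethylsilyl)oxy]-2-methylpropanoyl chloride | ClC(=O)[C@@H](C)CO[Si](C)(C)C(C)(C)C
F9 | step 26 | allyl ester of 35 | C=C[C@]1(C)C[C@@H](OC(=O)[C@@H](C)CO[Si](C)(C)C(C)(C)C)[C@@H](C(=C)C(=O)OCC=C)[C@@H](O[Si](CC)(CC)CC)[C@H]1C(=C)CO[Si](C)(C)C(C)(C)C
F10 | step 26 | allyl ester of 36 | C=C[C@]1(C)C[C@@H](OC(=O)[C@@H](C)CO)[C@@H](C(=C)C(=O)OCC=C)[C@@H](O)[C@H]1C(=C)CO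
A1 | alternative 1 | cis-5-[(tert-butyldimethylsilyl)oxy]-3-{[(triisopropylsilyl)oxy]methyl}cyclohex-2-en-1-ol | O[C@H]1C=C(CO[Si](C(C)C)(C(C)C)C(C)C)C[C@@H](O[Si](C)(C)C(C)(C)C)C1
A2 | alternative 1 | 4-[(tert-butyldimethylsilyl)oxy]-6-{[(triisopropylsilyl)oxy]methyl}bicyclo[4.1.0]heptan-2-ol (cyclopropane methylene cis to both oxygens) | O[C@H]1[C@H]2C[C@@]2(CO[Si](C(C)C)(C(C)C)C(C)C)C[C@@H](O[Si](C)(C)C(C)(C)C)C1
A3 | alternative 2 | (R)-5-[(tert-butyldimethylsilyl)oxy]-3-methylcyclohex-2-en-1-one | CC1=CC(=O)C[C@H](O[Si](C)(C)C(C)(C)C)C1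
A4 | alternative 2 | 1-{[(2-bromoprop-2-en-1-yl)oxy]methyl}-4-methoxybenzene | C=C(Br)COCc1ccc(OC)cc1
A5 | alternative 2 | 5-[(tert-butyldimethylsilyl)oxy]-3-ethenyl-2-{3-[(4-methoxybenzyl)oxy]prop-1-en-2-yl}-3-methylcyclohexan-1-one (C2 alkenyl and C5 silyloxy cis to the C3 methyl) | C=C[C@]1(C)C[C@@H](O[Si](C)(C)C(C)(C)C)CC(=O)[C@H]1C(=C)COCc2ccc(OC)cc2
A6 | alternative 3 | allyl (E)-2-(acetoxymethyl)-5-{3-[(tert-butyldimethylsilyl)oxy]prop-1-en-2-yl}-6-ethenyl-6-methyl-8-oxo-4-[(triethylsilyl)oxy]oct-2-enoate (C5, C6 and C10 centres as in 36) | O=CC[C@@](C)(C=C)[C@H](C(=C)CO[Si](C)(C)C(C)(C)C)[C@H](O[Si](CC)(CC)CC)/C=C(/C(=O)OCC=C)COC(C)=O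
A7 | alternative 3 | allyl 2-{3-{3-[(tert-butyldimethylsilyl)oxy]prop-1-en-2-yl}-4-ethenyl-4-methyl-6-oxo-2-[(triethylsilyl)oxy]cyclohexyl}prop-2-enoate (all-cis as in 36) | C=C[C@]1(C)CC(=O)[C@@H](C(=C)C(=O)OCC=C)[C@@H](O[Si](CC)(CC)CC)[C@H]1C(=C)CO[Si](C)(C)C(C)(C)C
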